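Count the chains first. You asked for a quick number on this flask, and here is what I have to go on:

| setting | noon | dawn | midnight | flask |
|---|---|---|---|---|
| free monomer | 0.050 M | 0.050 M | 0.050 M | 0.050 M |
| protic impurity | 2.5 mM | 2.5 mM | 5 mM | 2.50 mM |
| initiator | 5 mol% | 5 mol% | 5 mol% | 5 mol% |
| stray impurity | 0.60 mM | 2.4 mM | 1.2 mM | 1.2 mM |
| remark | run made earlier | run made earlier | run made earlier |  |
| time |  |  |  | 12 min |

| run | time / min | monomer in chains / % | free monomer / % |
|---|---|---|---|
| noon | 1.00 | 32 | 65 |
| noon | 2.00 | 52 | 43 |
| noon | 3.00 | 61 | 35 |
| noon | 6.00 | 67 | 24 |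
| noon | 12.0 | 68 | 29 |
| dawn | 2.50 | 12 | 87 |
| dawn | 5.00 | 11 | 88 |
| dawn | 8.00 | 10 | 83 |
| dawn | 10.0 | 11 | 87 |
| dawn | 12.0 | 11 | 85 |
| midnight | 2.50 | 42 | 48 |
| midnight | 5.00 | 49 | 40 |
| midnight | 8.00 | 52 | 37 |
| midnight | 10.0 | 52 | 35 |
| midnight | 12.0 | 54 | 35 |

(standard deviation of a reading: 1.5 percentage points)

1. average number of monomer units in a chain (chains begun, living or dead) at 12 min
2. part of the free monomer that has reacted at 12 min

- the average divides the monomer in chains by the number of chains begun, living and dead together
- the earlier runs do not show the number of chains; that part of a forecast is a guess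

The flask's initiator charge is 2.50 mM, more than its 1.2 mM of stray impurity, and my bet is that the two cancel one for one, with stray impurity as the limiting reagent of that titration, so I carry the initiator surplus, the initiator charge minus the stray impurity, here 1.30 mM. At one end the dawn run has a surplus of 0.100 mM and reads 11% monomer in chains at 12.0 min, and at the other the noon run has 1.90 mM and reads 68% at 12.0 min. The midnight run joins them, having this flask's surplus, but its two columns sum to 89.0% at 12.0 min, which fits protic impurity taking about 10.0% of the monomer. Scaling its 54% to the monomer this flask has available, I expect 57.0% in chains, so c near 62.0%, and, if each unit of surplus begins one chain, an average of 21.9.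

Your forecast gives 13 and 62.5%, and of the number of chains it says: “Chains begun are a guess: 2.5 mM if stray impurity kills after initiation, fewer if it destroys initiator.” It allows 22 as the other case; we part on which case to commit to.

The flask gives 21.4 and 60.6%.

    free monomer + initiator → living end + monomer in chains (k = 0.740 /M/s)
    free monomer + living end → monomer in chains + living end, rate k2*[living end]*[free monomer] (k = 6.92 /M/s)
    living end → dead end A (k = 0.0106 /s)
    protic impurity + free monomer → quenched substrate (k = 3.07 /M/s)
    initiator + stray impurity → spent initiator B (k = 723 /M/s)

At 12.0 min the flask holds 0.00130 M of dead end A, close to the surplus, beside 0.00120 M of spent initiator B. The neighbouring flask, with 3.0 × 10⁻⁴ M of stray impurity, has a surplus of 2.20 mM and holds 0.00220 M of dead end A. Dividing its 73.7% of monomer in chains by that surplus gives 16.8, and that neighbouring flask stands at 16.8.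

The earlier runs and the new flask were computed on assumed constants.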